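The isoflavone is disconnected at the C3–C4 bond of the pyranone ring (ring C). C4, the ring carbonyl on A-ring carbon C4a, and C3, the carbon carrying the B ring, can both begin as carbonyl carbons: an A-ring aldehyde and a B-ring aryl ketone joined through O1–C2 as the phenacyl ether of a salicylaldehyde. A triazolylidene carbene reverses the polarity of the aldehyde, which then adds to the ketone: one operation forms C3–C4, closes ring C and leaves a C3 carbinol that is afterwards eliminated across C2–C3. The precursor is that keto aldehyde, with the B-ring phenol masked as a benzyl ether.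

Key step: step 6

Assumption: the target SMILES has no stereocentre and no stereogenic double bond, so the "single enantiomer" is the achiral compound itself. The only stereocentre on the route (C3 of 9) is made racemic on purpose and is removed in step 7.

Assumption: 1-(2,3-dihydroxyphenyl)ethanone (2',3'-dihydroxyacetophenone) is taken as a catalogue compound. It already carries the two-carbon ketone side chain, which keeps the B-ring branch to three steps.

Remark: in a 2-(phenacyloxy)benzaldehyde the aldol of the OCH2 group onto the aldehyde is not held back by ring strain. It is the first stage of the Rap–Stoermer synthesis of 2-aroylbenzofurans. It is therefore treated as a real competitor in steps 5 and 6 and is answered by mild, weakly basic conditions.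

Step 1
Reactants: 1 1-(2,3-dihydroxyphenyl)ethanone
Product: 2 1-[3-(benzyloxy)-2-hydroxyphenyl]ethanone
Conditions: NaH (2.1 equiv), DMSO–THF, 20 °C; then BnBr (1.0 equiv), 20 °C; aq. HCl work-up
Reagents that add atoms: benzyl bromide, BrCc1ccccc1
Why: Williamson ether synthesis on the catechol dianion: the 2-oxide is conjugated with the acetyl group, chelated to sodium and flanked on both sides, so one equivalent of benzyl bromide should alkylate the more basic, more exposed 3-oxide, as is established for dianions of ortho-acyl catechols such as 2,3-dihydroxybenzaldehyde.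

Step 2
Reactants: 2 1-[3-(benzyloxy)-2-hydroxyphenyl]ethanone
Product: 3 1-[3-(benzyloxy)-2-methoxyphenyl]ethanone
Conditions: MeI (1.5 equiv), K2CO3 (2 equiv), DMF, 40 °C
Reagents that add atoms: iodomethane, CI
Why: Williamson methylation of the chelated 2-hydroxyl with a small electrophile; potassium carbonate deprotonates the phenol but is too weak to enolise the methyl ketone enough for C-methylation.

Step 3
Reactants: 3 1-[3-(benzyloxy)-2-methoxyphenyl]ethanone
Product: 4 1-[3-(benzyloxy)-2-methoxyphenyl]-2-bromoethanone
Conditions: CuBr2 (2.1 equiv), EtOAc–CHCl3 (1:1), reflux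
Reagents that add atoms: copper(II) bromide, Br[Cu]Br
Why: King–Ostrum α-bromination of an aryl methyl ketone with copper(II) bromide, which brominates the enol at the side chain in preference to the alkoxy-substituted ring, stops at the monobromide and is routinely used on benzyloxyacetophenones.

Step 4
Reactants: 5 3,4,5-trimethoxyphenol
Product: 7 6-hydroxy-2,3,4-trimethoxybenzaldehyde, via 2-(hydroxymethyl)-3,4,5-trimethoxyphenol 6 (not isolated)
Conditions: MgCl2 (1.5 equiv), Et3N (3.75 equiv), (CH2O)n (6 equiv), MeCN, reflux; aq. HCl work-up
Reagents that add atoms: paraformaldehyde (reacts as formaldehyde), C=O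
Why: Magnesium-mediated ortho-formylation of a phenol (Casnati–Skattebøl): formaldehyde is delivered within the magnesium phenoxide to an ortho carbon and the benzylic alkoxide so formed is oxidised by a second formaldehyde through Oppenauer-type hydride transfer; the two free ring positions of 5 are equivalent, so only one aldehyde can form.

Step 5
Reactants: 7 6-hydroxy-2,3,4-trimethoxybenzaldehyde; 4 1-[3-(benzyloxy)-2-methoxyphenyl]-2-bromoethanone
Product: 8 6-{2-[3-(benzyloxy)-2-methoxyphenyl]-2-oxoethoxy}-2,3,4-trimethoxybenzaldehyde
Conditions: K2CO3 (1.3 equiv), acetone, 20 °C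
Reagents that add atoms: none
Why: Williamson ether synthesis between a salicylaldehyde phenoxide and a phenacyl bromide, a very reactive SN2 electrophile; the Rap–Stoermer follow-up (aldol of the OCH2 group onto the aldehyde, then dehydration to a 2-aroylbenzofuran) needs heat or stronger base and is slowed further here by the electron-rich, doubly ortho-substituted aldehyde.

Step 6
Reactants: 8 6-{2-[3-(benzyloxy)-2-methoxyphenyl]-2-oxoethoxy}-2,3,4-trimethoxybenzaldehyde
Product: 9 rac-3-[3-(benzyloxy)-2-methoxyphenyl]-3-hydroxy-5,6,7-trimethoxychroman-4-one
Conditions: 2-(pentafluorophenyl)-6,7-dihydro-5H-pyrrolo[2,1-c][1,2,4]triazol-2-ium tetrafluoroborate (20 mol %), Et3N (20 mol %), toluene, 20→40 °C, Ar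
Reagents that add atoms: none
Why: The triazolylidene freed by Et3N adds to the aldehyde carbon (future C4), proton transfer gives the Breslow intermediate, and this acyl-anion equivalent attacks the tethered aryl ketone (future C3); collapse of the adduct releases the carbene and leaves the α-hydroxy ketone. The closest known reaction type is the carbene-catalysed intramolecular crossed aldehyde–ketone benzoin of 2-(2-oxoalkoxy)benzaldehydes to 3-hydroxychroman-4-ones. The pyranone ring closes in a 6-exo-trig mode, since the enaminol carbon attacks a ketone C=O that lies outside the new ring. The C3 carbinol is the only new stereocentre; with an achiral catalyst nothing controls it, and the racemate is what is wanted because step 7 removes the centre. The step needs chemoselectivity for the crossed benzoin over the amine-mediated aldol of the OCH2 group onto the aldehyde and over intermolecular homo-benzoin: only the aldehyde can become an acyl-anion equivalent, the ketone sits five atoms away, and the acidic N-C6F5 triazolium needs only a catalytic tertiary amine that should not enolise the ketone. The flat, compact carbene is chosen because the aldehyde carries two ortho substituents.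

Step 7
Reactants: 9 rac-3-[3-(benzyloxy)-2-methoxyphenyl]-3-hydroxy-5,6,7-trimethoxychroman-4-one
Product: 11 3-[3-(benzyloxy)-2-methoxyphenyl]-5,6,7-trimethoxy-4H-chromen-4-one, via C3 chlorosulfite ester 10 (not isolated)
Conditions: SOCl2 (1.5 equiv), pyridine (5 equiv), CH2Cl2, 0→20 °C
Reagents that add atoms: thionyl chloride, O=S(Cl)Cl (its S, O and Cl are held only in 10; none remains in 11)
Why: Dehydration of a tertiary benzylic alcohol through its chlorosulfite by pyridine-mediated E2 elimination: C2 carries the only β-hydrogens and loss of one of them gives the conjugated 4-pyranone, so a single alkene is possible and the racemic C3 centre disappears.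

Step 8
Reactants: 11 3-[3-(benzyloxy)-2-methoxyphenyl]-5,6,7-trimethoxy-4H-chromen-4-one
Product: 12 3-(3-hydroxy-2-methoxyphenyl)-5,6,7-trimethoxy-4H-chromen-4-one
Conditions: H2 (1 atm), 10% Pd/C, EtOAc, 20 °C
Reagents that add atoms: none
Why: Catalytic hydrogenolysis of a benzyl aryl ether; the C2=C3 bond of the chromone is a vinylogous ester double bond that is hydrogenated much more slowly than the O–benzyl bond is cleaved, so the reaction is stopped when 11 is consumed.

Compound list
1 | 1-(2,3-dihydroxyphenyl)ethanone | CC(=O)c1cccc(O)c1O | starting material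
2 | 1-[3-(benzyloxy)-2-hydroxyphenyl]ethanone | CC(=O)c1cccc(OCc2ccccc2)c1O | intermediate
3 | 1-[3-(benzyloxy)-2-methoxyphenyl]ethanone | CC(=O)c1cccc(OCc2ccccc2)c1OC | intermediate
4 | 1-[3-(benzyloxy)-2-methoxyphenyl]-2-bromoethanone | O=C(CBr)c1cccc(OCc2ccccc2)c1OC | intermediate
5 | 3,4,5-trimethoxyphenol | COc1cc(O)cc(OC)c1OC | starting material
6 | 2-(hydroxymethyl)-3,4,5-trimethoxyphenol (not isolated) | COc1cc(O)c(CO)c(OC)c1OC | intermediate
7 | 6-hydroxy-2,3,4-trimethoxybenzaldehyde | COc1cc(O)c(C=O)c(OC)c1OC | intermediate
8 | 6-{2-[3-(benzyloxy)-2-methoxyphenyl]-2-oxoethoxy}-2,3,4-trimethoxybenzaldehyde | COc1cc(OCC(=O)c2cccc(OCc3ccccc3)c2OC)c(C=O)c(OC)c1OC | intermediate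
9 | rac-3-[3-(benzyloxy)-2-methoxyphenyl]-3-hydroxy-5,6,7-trimethoxychroman-4-one (racemic at C3) | COc1cc2OCC(O)(c3cccc(OCc4ccccc4)c3OC)C(=O)c2c(OC)c1OC | intermediate
10 | 3-[3-(benzyloxy)-2-methoxyphenyl]-5,6,7-trimethoxy-4-oxochroman-3-yl chlorosulfite (racemic, not isolated) | COc1cc2OCC(OS(=O)Cl)(c3cccc(OCc4ccccc4)c3OC)C(=O)c2c(OC)c1OC | intermediate
11 | 3-[3-(benzyloxy)-2-methoxyphenyl]-5,6,7-trimethoxy-4H-chromen-4-one | COc1cc2occ(-c3cccc(OCc4ccccc4)c3OC)c(=O)c2c(OC)c1OC | intermediate
12 | 3-(3-hydroxy-2-methoxyphenyl)-5,6,7-trimethoxy-4H-chromen-4-one (achiral) | COc1cc2occ(-c3cccc(O)c3OC)c(=O)c2c(OC)c1OC | target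

Total step count: 8
Longest linear sequence: 7 steps (steps 1, 2, 3, 5, 6, 7, 8); step 4 is a one-step side branch.

Steps most likely to fail

Step 6. The carbene may add too slowly to the electron-rich, doubly ortho-substituted aldehyde, so that amine-mediated aldol condensation of the phenacyl ether or slow decomposition overtakes ring closure. The fallback gives up the polarity reversal and builds the same isoflavone by the classical deoxybenzoin route. It sets out from ketone 3 and phenol 5. Willgerodt–Kindler reaction of 3 (S8, morpholine, 130 °C) should give 2-[3-(benzyloxy)-2-methoxyphenyl]-1-(morpholin-4-yl)ethanethione F1. Hydrolysis (KOH, aq. EtOH, reflux, then acid) should give [3-(benzyloxy)-2-methoxyphenyl]acetic acid F2. Friedel–Crafts acylation of 5 with F2 (BF3·OEt2, 70 °C), at one of its two equivalent free positions, should give the deoxybenzoin 2-[3-(benzyloxy)-2-methoxyphenyl]-1-(6-hydroxy-2,3,4-trimethoxyphenyl)ethanone F3. Condensation of F3 with DMF dimethyl acetal (toluene, 100 °C) should insert C2 and close the pyranone ring to give 11, where the fallback comes back to the route before step 8.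

Step 5. Under the carbonate the ether, once formed, may undergo aldol addition of its OCH2 group to the neighbouring aldehyde and dehydrate to a benzofuran, or the chelated phenol may be alkylated too slowly. The fallback forms the ether before the aldehyde is in place. It sets out from phenol 5 and bromide 4: etherification (K2CO3, acetone, 20 °C) should give 1-[3-(benzyloxy)-2-methoxyphenyl]-2-(3,4,5-trimethoxyphenoxy)ethanone F4, which has no aldehyde to condense with. Vilsmeier–Haack formylation of its tetra-oxygenated ring (POCl3, DMF, 0→20 °C, then aq. NaOAc), at either of the two equivalent positions ortho to the ether oxygen, should give 8, where the fallback comes back to the route. The acyl-deactivated B ring and, at this temperature, the ketone should stay untouched. Step 4 is then not needed.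

Step 7. The chlorosulfite may be substituted or may ionise instead of eliminating, giving chloride at C3 or an α-ketol-type aryl shift. The fallback removes the C3 oxygen reductively and then restores the unsaturation by dehydrogenation. It sets out from 9: SmI2 (THF–MeOH, −78 °C) should cleave the C–O bond α to the ketone, as in the reduction of benzoins to deoxybenzoins, and give racemic 3-[3-(benzyloxy)-2-methoxyphenyl]-5,6,7-trimethoxychroman-4-one F5. DDQ (dioxane, reflux) should then dehydrogenate C2–C3 of this isoflavanone to give 11, where the fallback comes back to the route.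

Further compounds
F1 | step 6 | 2-[3-(benzyloxy)-2-methoxyphenyl]-1-(morpholin-4-yl)ethanethione | S=C(Cc1cccc(OCc2ccccc2)c1OC)N1CCOCC1
F2 | step 6 | [3-(benzyloxy)-2-methoxyphenyl]acetic acid | OC(=O)Cc1cccc(OCc2ccccc2)c1OC
F3 | step 6 | 2-[3-(benzyloxy)-2-methoxyphenyl]-1-(6-hydroxy-2,3,4-trimethoxyphenyl)ethanone | COc1cc(O)c(C(=O)Cc2cccc(OCc3ccccc3)c2OC)c(OC)c1OC
F4 | step 5 | 1-[3-(benzyloxy)-2-methoxyphenyl]-2-(3,4,5-trimethoxyphenoxy)ethanone | COc1cc(OCC(=O)c2cccc(OCc3ccccc3)c2OC)cc(OC)c1OC
F5 | step 7 | rac-3-[3-(benzyloxy)-2-methoxyphenyl]-5,6,7-trimethoxychroman-4-one | COc1cc2OCC(c3cccc(OCc4ccccc4)c3OC)C(=O)c2c(OC)c1OC
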